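The coupling partner is the reagent whose balance I write for this flask. Its charge divides among coupling with either substrate, quenching by the protic impurity, homo dimer (two per turn), decomposition and what remains. From that balance I take the partner yield Y, substrate coupled per partner charged, so that the reacted part c is Y times the partner charge over the two substrates charged.

| flask | left-handed substrate | right-handed substrate | coupling partner | protic impurity | catalyst | remark | time |
|---|---|---|---|---|---|---|---|
| Friday's | 0.052 M | 0.052 M | 0.078 M | 0.052 M | 2.8 mM | run made earlier |  |
| Thursday's | 0.052 M | 0.052 M | 0.31 M | 0.052 M | 2.8 mM | run made earlier |  |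
| Sunday's | 0.052 M | 0.052 M | 0.156 M | 0.078 M | 2.8 mM | run made earlier |  |
| flask | 0.052 M | 0.052 M | 0.156 M | 0.0520 M | 2.8 mM |  | 3.0 h |

| run | time / min | left-handed substrate / % | right-handed substrate / % |
|---|---|---|---|
| Friday's | 8.00 | 48.3 | 49.2 |
| Friday's | 15.0 | 45.9 | 48.7 |
| Friday's | 30.0 | 45.0 | 48.6 |
| Friday's | 60.0 | 42.9 | 47.9 |
| Friday's | 120 | 40.9 | 46.9 |
| Thursday's | 10.0 | 43.1 | 46.4 |
| Thursday's | 25.0 | 37.7 | 45.4 |
| Thursday's | 50.0 | 32.4 | 42.9 |
| Thursday's | 80.0 | 29.8 | 42.7 |
| Thursday's | 120 | 27.5 | 40.1 |
| Sunday's | 8.00 | 46.4 | 49.1 |
| Sunday's | 15.0 | 44.9 | 47.9 |
| Sunday's | 30.0 | 41.7 | 46.2 |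
| Sunday's | 60.0 | 38.8 | 45.9 |
| Sunday's | 120 | 37.0 | 44.8 |

(each reading ± 0.5 percentage points)

- catalyst is single-handed; left-handed substrate and right-handed substrate are mirror images of each other, charged as a racemate, each of them at the stated concentration
- what may be going on: coupling partner + catalyst + left-handed substrate -> catalyst + left-handed product; coupling partner + catalyst + right-handed substrate -> catalyst + right-handed product; coupling partner -> decomposed reagent; 2 coupling partner -> homo dimer; coupling partner + protic impurity -> quenched reagent
- an excess is below zero if the other one leads

* part of the left-handed substrate and right-handed substrate charged together that has reacted at 3.0 h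
* excess of left-handed product over right-handed product in the product at 3.0 h
* excess of right-handed substrate over left-handed substrate among what is left of the two at 3.0 h

Which given number must be known well? The partner charge must: from Friday's run to Thursday's it rises from 0.078 M to 0.31 M, and c at 120 min rises from 12.2 % to 32.4 %. The impurity counts as well: Sunday's run, with the flask's partner charge but 0.078 M of impurity, gives 18.2 %, about 2.2 percentage points below my estimate for 0.0520 M of impurity at that time, taken from the mean partner yield of Friday's and Thursday's runs. The catalyst needs no number of its own, since the flask holds the 2.8 mM of the runs.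

Now the number. Y at 120 min reads 16.3 % on Friday and 10.9 % on Thursday. These runs share the flask's impurity, and its partner charge lies midway between theirs on a log scale, so I take their mean, 13.6 %. Sunday's curve, continued linearly in ln t to 3.0 h, adds 1.7 points to c. My partner yield, substrate coupled per partner charged, is then 14.7 %, which gives c = 22.0 %. I take eP from Sunday's run, 42.9 %. The racemate's balance, eS = eP·c/(1−c), then gives 12.1 %.

The forecast's way is “Interpolating on partner minus impurity”, and it says 23.6 %, 42.4 % and 13.1 %.

The flask gives c = 23.0 %, eP = 43.7 % and eS = 13.0 %, so Y is 15.3 %.

    coupling partner + catalyst + left-handed substrate → catalyst + left-handed product (k = 24.4 /M²/min)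
    coupling partner + catalyst + right-handed substrate → catalyst + right-handed product (k = 8.44 /M²/min)
    coupling partner → decomposed reagent (k = 0.00270 /min)
    2 coupling partner → homo dimer (k = 0.0875 /M/min)
    coupling partner + protic impurity → quenched reagent (k = 0.364 /M/min)

In this flask the half-life of the left-handed substrate by coupling is 1.9 h at 0.230 h, yet the coupling partner is down to 49.4 % of its charge by 0.300 h. At 3.0 h the partner, charged in excess of the two substrates together, stands at 4.8 % of its charge, less than the 67 % of the left-handed substrate. A neighbouring flask charged with 0.062 M of partner gets 8.76 % from my Y, and it reacts 10.5 %, a partner yield of 17.7 %.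

The earlier runs and the new flask come from a simulation from invented constants, noise included.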